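The dihydropyran ring is disconnected at C2–C3. The O1–C2(CH3)2–C3H(OH) unit is read as a cyclic enol ether O1–C2(CH3)=C3 that has been epoxidised and methylated, so the C2–C3 bond is made as a C=C bond by ring-closing olefin metathesis. The precursor is a benzophenone whose phenol oxygen O1 carries an isopropenyl group (C2) and whose neighbouring ring carbon C4a carries an allyl group (C4, C3) delivered from O1 itself by Claisen rearrangement; ethylene is lost on closure. Reagent-controlled (Shi) epoxidation then sets C3, AlMe3 supplies the second methyl at C2, and C6-prenylation completes the molecule.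

Key step: step 5

Remark: compounds 1–5 use benzophenone numbering (C1 = ring carbon bearing the benzoyl group), the bicyclic compounds use chromane numbering (O1, C2, C3, C4, C4a, C5–C8, C8a); 1 and all reagents are taken as commercial.

Step 1
Reactants: 1 (2,4,6-trihydroxyphenyl)(phenyl)methanone (2,4,6-trihydroxybenzophenone)
Product: 2 [2-hydroxy-4,6-bis(methoxymethoxy)phenyl](phenyl)methanone
Conditions: MOMCl (2.2 equiv), iPr2NEt, CH2Cl2, 0 °C → rt
Reagents that add atoms: chloromethyl methyl ether, COCCl
Why: O-alkylation with MOMCl should take the 4-OH and one of the two equivalent ortho OH groups, while the last OH is held back by its hydrogen bond to the ketone, the usual selectivity of 2,4,6-trihydroxyaryl ketones.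

Step 2
Reactants: 2 [2-hydroxy-4,6-bis(methoxymethoxy)phenyl](phenyl)methanone
Product: 3 [4,6-bis(methoxymethoxy)-2-(prop-2-en-1-yloxy)phenyl](phenyl)methanone
Conditions: allyl bromide, K2CO3, DMF, 60 °C
Reagents that add atoms: allyl bromide, C=CCBr
Why: Williamson O-allylation of the only free phenol, with carbonate in DMF at 60 °C to break the hydrogen bond to the ketone.

Step 3
Reactants: 3 [4,6-bis(methoxymethoxy)-2-(prop-2-en-1-yloxy)phenyl](phenyl)methanone
Product: 4 [2-hydroxy-4,6-bis(methoxymethoxy)-3-(prop-2-en-1-yl)phenyl](phenyl)methanone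
Conditions: N,N-diethylaniline, 190 °C
Reagents that add atoms: none
Why: Aromatic Claisen rearrangement ([3,3] shift, then tautomerisation) should deliver the allyl group to C3, the only free ortho position of O2 (the other bears the benzoyl group), and set the phenol free again.

Step 4
Reactants: 4 [2-hydroxy-4,6-bis(methoxymethoxy)-3-(prop-2-en-1-yl)phenyl](phenyl)methanone
Product: 5 [4,6-bis(methoxymethoxy)-3-(prop-2-en-1-yl)-2-(prop-1-en-2-yloxy)phenyl](phenyl)methanone
Conditions: isopropenylboronic acid pinacol ester (3 equiv), Cu(OAc)2 (30 mol %), pyridine, 4 Å MS, O2 (1 atm), ClCH2CH2Cl, 50 °C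
Reagents that add atoms: isopropenylboronic acid pinacol ester, CC(=C)B1OC(C)(C)C(C)(C)O1
Why: Chan–Lam–Evans oxidative O-alkenylation of the single free phenol with an alkenylboronate under divalent copper and O2, with excess boronate and mild heating to offset the hindered, hydrogen-bonded site.

Step 5
Reactants: 5 [4,6-bis(methoxymethoxy)-3-(prop-2-en-1-yl)-2-(prop-1-en-2-yloxy)phenyl](phenyl)methanone
Product: 6 [5,7-bis(methoxymethoxy)-2-methyl-4H-chromen-8-yl](phenyl)methanone
Conditions: second-generation Grubbs catalyst RuCl2(PCy3)(H2IMes)(=CHPh) (10 mol %), 1,4-benzoquinone (20 mol %), toluene (0.005 M), 80 °C, argon sparge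
Reagents that add atoms: none
Why: Ring-closing olefin metathesis by the Chauvin mechanism: the ruthenium benzylidene initiates at the monosubstituted allyl alkene, the new alkylidene adds across the 1,1-disubstituted isopropenyl ether in a [2+2] step, and cycloreversion releases the cyclic enol ether and a ruthenium methylidene that re-enters the cycle with loss of ethylene. The closest known reaction type is the metathesis of olefinic enol ethers to cyclic enol ethers, including 2-substituted dihydropyrans and benzo-fused 4H-chromenes. The 4H-pyran ring O1–C2–C3–C4–C4a–C8a is closed by forming the C2=C3 double bond between the internal carbons of the isopropenyl ether and the allyl group, both terminal CH2 groups leaving as ethylene. No stereocentre is formed. The step needs ring closure to outrun allyl-to-propenyl isomerisation (which would end in a benzofuran) and carbene capture by the enol ether; the ortho relationship of O1 and C4a holds the alkenes within reach, initiation at the allyl group avoids a Fischer carbene, and 1,4-benzoquinone scavenges ruthenium hydride. The hindered diaryl ketone and the methoxymethyl ethers should be inert to the catalyst.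

Step 6
Reactants: 6 [5,7-bis(methoxymethoxy)-2-methyl-4H-chromen-8-yl](phenyl)methanone
Product: 7 [(1aS,7aR)-4,6-bis(methoxymethoxy)-1a-methyl-1a,7a-dihydro-7H-oxireno[2,3-b]chromen-3-yl](phenyl)methanone, the (2S,3R)-2,3-epoxide of 6 in chromene numbering
Conditions: D-fructose-derived Shi ketone (30 mol %), Oxone (2KHSO5·KHSO4·K2SO4), K2CO3, Bu4NHSO4, MeCN–CH2(OMe)2/aq. Na2B4O7 buffer (pH 10.5), 0 °C; extractive work-up, crude used at once
Reagents that add atoms: potassium peroxymonosulfate (active component of Oxone), [K+].[O-]S(=O)(=O)OO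
Why: Shi asymmetric epoxidation of the trisubstituted enol ether through a spiro transition state, in which the fructose-derived dioxirane is expected to attack the face that makes C3 (R) (the same topological sense as for 1-phenylcyclohexene), while the 2-acylaryloxy oxygen, a vinylogous ester oxygen, should make the acetal epoxide about as robust to the basic buffer as an enol ester epoxide.

Step 7
Reactants: 7 [(1aS,7aR)-4,6-bis(methoxymethoxy)-1a-methyl-1a,7a-dihydro-7H-oxireno[2,3-b]chromen-3-yl](phenyl)methanone
Product: 8 [(3R)-3-hydroxy-5,7-bis(methoxymethoxy)-2,2-dimethyl-3,4-dihydro-2H-chromen-8-yl](phenyl)methanone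
Conditions: AlMe3 (3 equiv), CH2Cl2, −78 → 0 °C; aq. potassium sodium tartrate
Reagents that add atoms: trimethylaluminium, C[Al](C)C
Why: Lewis-acid opening of the 2-aryloxy epoxide at the acetal carbon C2 (oxocarbenium-like) with methyl transfer from aluminium, the known epoxidation/AlMe3 sequence of cyclic enol ethers; the C3–O bond is untouched, so (R) is kept and C2 becomes the achiral gem-dimethyl carbon.

Step 8
Reactants: 8 [(3R)-3-hydroxy-5,7-bis(methoxymethoxy)-2,2-dimethyl-3,4-dihydro-2H-chromen-8-yl](phenyl)methanone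
Product: 9 [(3R)-3,5,7-trihydroxy-2,2-dimethyl-3,4-dihydro-2H-chromen-8-yl](phenyl)methanone
Conditions: 3 M HCl, MeOH, 50 °C
Reagents that add atoms: none
Why: Acid-catalysed acetal exchange removes both MOM groups, while the tertiary-alkyl aryl ether of the chromane, the secondary alcohol at C3 and the diaryl ketone should tolerate dilute methanolic HCl.

Step 9
Reactants: 9 [(3R)-3,5,7-trihydroxy-2,2-dimethyl-3,4-dihydro-2H-chromen-8-yl](phenyl)methanone
Product: 10 [(3R)-3,5,7-trihydroxy-2,2-dimethyl-6-(3-methylbut-2-en-1-yl)-3,4-dihydro-2H-chromen-8-yl](phenyl)methanone (target)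
Conditions: prenyl bromide (1.1 equiv), 10% aq. KOH, 0 °C → rt
Reagents that add atoms: prenyl bromide, CC(C)=CCBr
Why: C-alkylation of the acylphloroglucinol phenoxide in water, where hydrogen-bonded phenoxide oxygens favour attack through carbon; C6, flanked by the two OH groups, is the only free ring position, and the C3 alcohol is not ionised.

Compound list
1 | (2,4,6-trihydroxyphenyl)(phenyl)methanone | O=C(c1ccccc1)c1c(O)cc(O)cc1O | starting material
2 | [2-hydroxy-4,6-bis(methoxymethoxy)phenyl](phenyl)methanone | O=C(c1ccccc1)c1c(O)cc(OCOC)cc1OCOC | intermediate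
3 | [4,6-bis(methoxymethoxy)-2-(prop-2-en-1-yloxy)phenyl](phenyl)methanone | O=C(c1ccccc1)c1c(OCC=C)cc(OCOC)cc1OCOC | intermediate
4 | [2-hydroxy-4,6-bis(methoxymethoxy)-3-(prop-2-en-1-yl)phenyl](phenyl)methanone | O=C(c1ccccc1)c1c(O)c(CC=C)c(OCOC)cc1OCOC | intermediate
5 | [4,6-bis(methoxymethoxy)-3-(prop-2-en-1-yl)-2-(prop-1-en-2-yloxy)phenyl](phenyl)methanone | O=C(c1ccccc1)c1c(OC(C)=C)c(CC=C)c(OCOC)cc1OCOC | intermediate
6 | [5,7-bis(methoxymethoxy)-2-methyl-4H-chromen-8-yl](phenyl)methanone | CC1=CCc2c(OCOC)cc(OCOC)c(C(=O)c3ccccc3)c2O1 | intermediate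
7 | [(1aS,7aR)-4,6-bis(methoxymethoxy)-1a-methyl-1a,7a-dihydro-7H-oxireno[2,3-b]chromen-3-yl](phenyl)methanone | C[C@@]12O[C@@H]1Cc1c(OCOC)cc(OCOC)c(C(=O)c3ccccc3)c1O2 | intermediate
8 | [(3R)-3-hydroxy-5,7-bis(methoxymethoxy)-2,2-dimethyl-3,4-dihydro-2H-chromen-8-yl](phenyl)methanone | CC1(C)Oc2c(C(=O)c3ccccc3)c(OCOC)cc(OCOC)c2C[C@H]1O | intermediate
9 | [(3R)-3,5,7-trihydroxy-2,2-dimethyl-3,4-dihydro-2H-chromen-8-yl](phenyl)methanone | CC1(C)Oc2c(C(=O)c3ccccc3)c(O)cc(O)c2C[C@H]1O | intermediate
10 | [(3R)-3,5,7-trihydroxy-2,2-dimethyl-6-(3-methylbut-2-en-1-yl)-3,4-dihydro-2H-chromen-8-yl](phenyl)methanone | CC(C)=CCc1c(O)c2c(c(C(=O)c3ccccc3)c1O)OC(C)(C)[C@H](O)C2 | target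

Total step count: 9. Longest linear sequence: 9 steps (1 → 10).

Steps most likely to fail

Step 4. Transmetalation and C–O bond formation at copper may be slowed by the two ortho substituents and the hydrogen bond to the ketone, so that protodeboronation and homocoupling of the boronate use up the reagent first. The fallback sets out from 4 and comes back at 5; it builds the enol ether in two polar steps in place of the copper coupling. Mitsunobu alkylation of 4 with 1-(phenylselanyl)propan-2-ol (from propylene oxide and PhSeNa; PPh3, DIAD, THF, 0 °C → rt) should give the β-seleno ether [4,6-bis(methoxymethoxy)-2-{[1-(phenylselanyl)propan-2-yl]oxy}-3-(prop-2-en-1-yl)phenyl](phenyl)methanone F1. Oxidation to the selenoxide (NaIO4, NaHCO3, MeOH–H2O) and syn-elimination on warming with iPr2NH, for which the only β-hydrogen sits on the oxygen-bearing carbon, should then give isopropenyl ether 5.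

Step 6. Facial discrimination by the dioxirane may be insufficient on this cyclic enol ether, or the acetal epoxide may be opened by water in the buffer before it can be methylated. The fallback sets out from 6 and comes back at 8; it moves stereocontrol to a ketone reduction. Anhydrous epoxidation of 6 with dimethyldioxirane (acetone–CH2Cl2, −78 → 0 °C) should give the racemic cis-epoxide rac-[4,6-bis(methoxymethoxy)-1a-methyl-1a,7a-dihydro-7H-oxireno[2,3-b]chromen-3-yl](phenyl)methanone F2. After evaporation this is opened in the same flask with AlMe3 (CH2Cl2, −78 → 0 °C) to the racemic alcohol rac-[3-hydroxy-5,7-bis(methoxymethoxy)-2,2-dimethyl-3,4-dihydro-2H-chromen-8-yl](phenyl)methanone F3. Dess–Martin oxidation (NaHCO3, CH2Cl2) should give the chroman-3-one [5,7-bis(methoxymethoxy)-2,2-dimethyl-3-oxo-3,4-dihydro-2H-chromen-8-yl](phenyl)methanone F4. Corey–Bakshi–Shibata reduction with the (S)-configured B-methyl oxazaborolidine and catecholborane (toluene, −78 °C) distinguishes the quaternary C2 from the C4 methylene, should leave the hindered diaryl ketone alone, and should return (R)-alcohol 8.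

Step 9. O-alkylation of the phenoxides and a second C-alkylation at C6 (dearomatisation to a dienone) may compete with mono-C-prenylation. The fallback sets out from 9 and comes back at 10; it delivers the prenyl group intramolecularly from the C5 oxygen. Copper-catalysed O-alkylation of the more acidic, non-chelated 5-OH of 9 with 3-chloro-3-methylbut-1-yne (CuCl2 cat., DBU, MeCN, 0 °C) should give the propargyl ether {(3R)-3,7-dihydroxy-2,2-dimethyl-5-[(2-methylbut-3-yn-2-yl)oxy]-3,4-dihydro-2H-chromen-8-yl}(phenyl)methanone F5. Semihydrogenation (H2, Lindlar catalyst: Pd on CaCO3 poisoned with Pb(OAc)2, quinoline, EtOAc) should give the 1,1-dimethylallyl ether {(3R)-3,7-dihydroxy-2,2-dimethyl-5-[(2-methylbut-3-en-2-yl)oxy]-3,4-dihydro-2H-chromen-8-yl}(phenyl)methanone F6. Aromatic Claisen rearrangement (toluene, 110 °C), for which C6 is the only free ortho position, should then give 10.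

Further compounds
F1 | step 4 | [4,6-bis(methoxymethoxy)-2-{[1-(phenylselanyl)propan-2-yl]oxy}-3-(prop-2-en-1-yl)phenyl](phenyl)methanone (racemic) | O=C(c1ccccc1)c1c(OC(C)C[Se]c2ccccc2)c(CC=C)c(OCOC)cc1OCOC
F2 | step 6 | rac-[4,6-bis(methoxymethoxy)-1a-methyl-1a,7a-dihydro-7H-oxireno[2,3-b]chromen-3-yl](phenyl)methanone (cis-fused, racemic) | CC12OC1Cc1c(OCOC)cc(OCOC)c(C(=O)c3ccccc3)c1O2
F3 | step 6 | rac-[3-hydroxy-5,7-bis(methoxymethoxy)-2,2-dimethyl-3,4-dihydro-2H-chromen-8-yl](phenyl)methanone | CC1(C)Oc2c(C(=O)c3ccccc3)c(OCOC)cc(OCOC)c2CC1O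
F4 | step 6 | [5,7-bis(methoxymethoxy)-2,2-dimethyl-3-oxo-3,4-dihydro-2H-chromen-8-yl](phenyl)methanone | CC1(C)Oc2c(C(=O)c3ccccc3)c(OCOC)cc(OCOC)c2CC1=O
F5 | step 9 | {(3R)-3,7-dihydroxy-2,2-dimethyl-5-[(2-methylbut-3-yn-2-yl)oxy]-3,4-dihydro-2H-chromen-8-yl}(phenyl)methanone | CC1(C)Oc2c(C(=O)c3ccccc3)c(O)cc(OC(C)(C)C#C)c2C[C@H]1O
F6 | step 9 | {(3R)-3,7-dihydroxy-2,2-dimethyl-5-[(2-methylbut-3-en-2-yl)oxy]-3,4-dihydro-2H-chromen-8-yl}(phenyl)methanone | CC1(C)Oc2c(C(=O)c3ccccc3)c(O)cc(OC(C)(C)C=C)c2C[C@H]1O
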